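**Remarks.** Labdane-type locants are used: C4 = CMe2, C5 = ring-fusion CH, C10 = ring-fusion C–CH3, C8=C9 = ring alkene, C11/C12 = CH2CH2 on C9, C13=C14 = chain alkene, C24 = CH2OH carbon on C13, C16 = carbinol carbon, C17–C20 = butenolide. The sense of induction in steps 7 and 13 is assigned from the accepted catalyst models; the mirror-image catalyst gives the mirror-image product.

**Plan**
1. Retrosynthesis: cut C13=C14 (silicon-tethered ring-closing metathesis) into bicyclic 2-methylidene alcohol 20 and butenolide carbinol 28. After adding back a C1=C2 bond and a C6 ketone, cut C3–C4 and C5–C10 together as one [4+2], giving acyclic tetraenone 12.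
2. Enabling feature: the six carbons of ring A (C1–C5, C10) map onto a diene C10=C1–C2=C3 plus a dienophile C4=C5. The other four atoms of ring B (C6–C9) are the tether, which already holds the tetrasubstituted C8=C9 bond of the target. C6, a CH2 in the target, can carry a removable carbonyl that activates C4=C5.
3. Forward, chain: a senecioate (C7–C10) and prenal (C4–C6) give a δ-lactone that locks C8=C9; then C1 (Colvin), C20 and C2–C3 (carboalumination/vinylation). Rings A and B form together in step 7; C1=C2 and C6=O are removed in steps 8 and 9.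
4. Forward, side chain: the C9 chain end becomes a 2-methylidene alcohol, the butenolide carbinol comes from furan-3-carbaldehyde, the two are tied through iPr2Si, metathesis closes C13=C14 and HF frees the diol.
5. Stereochemistry: C10 from the chiral Lewis acid in the endo cycloaddition; C5 by equilibration α to the C6 ketone to the trans-fused series; C16 from Keck allylation; C13=C14 (Z) from the eight-membered silacycle; C8=C9 from the lactone ring.

Key step: step 7

**Step 1**
Reactants: 1 ethyl 3-methylbut-2-enoate; 2 benzyl 4-bromobutyl ether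
Product: 3 ethyl 2-[4-(benzyloxy)butyl]-3-methylbut-3-enoate (racemic)
Conditions: LDA, THF–DMPU, −78 °C; then 2, NaI (cat.), −78 → 0 °C
Reagents that add atoms: none
Why: Deconjugative α-alkylation of the lithium dienolate of a 3-methylbut-2-enoate with a primary bromide is a standard enolate alkylation and puts the C11–C24 chain on the future C9 (the α-stereocentre is erased in step 2).

**Step 2**
Reactants: 3 ethyl 2-[4-(benzyloxy)butyl]-3-methylbut-3-enoate; 4 3-methylbut-2-enal
Product: 6 3-[4-(benzyloxy)butyl]-4-methyl-6-(2-methylprop-1-en-1-yl)-5,6-dihydro-2H-pyran-2-one (racemic), via (Z)-hydroxy ester 5 (not isolated)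
Conditions: LDA, THF, −78 °C; then 4, −78 → 23 °C, then 50 °C
Reagents that add atoms: none
Why: Vinylogous aldol addition followed by lactonisation: the α-carbon of the dienolate is fully substituted, so the reversible α-adduct drains into the γ-adduct at C7, and only the (Z)-alkoxide 5 can close the δ-lactone, which fixes C7 cis to C10 across the tetrasubstituted C8=C9 bond (C6 is formed racemic and is oxidised in step 6).

**Step 3**
Reactants: 6 the δ-lactone
Product: 7 3-[4-(benzyloxy)butyl]-4-methyl-6-(2-methylprop-1-en-1-yl)-5,6-dihydro-2H-pyran-2-ol (lactol, mixture of isomers)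
Conditions: DIBAL-H (1.05 equiv), CH2Cl2, −78 °C; Rochelle salt work-up
Reagents that add atoms: none
Why: Partial DIBAL-H reduction of an α,β-unsaturated δ-lactone stops at the lactol because the tetrahedral aluminate is stable at −78 °C.

**Step 4**
Reactants: 7 the lactol
Product: 9 (6Z)-7-[4-(benzyloxy)butyl]-2,6-dimethylnona-2,6-dien-8-yn-4-ol, via (Z)-hydroxy enal 8 (not isolated)
Conditions: TMSCHN2, LDA, THF, −78 °C; then 7, −78 → 23 °C
Reagents that add atoms: (trimethylsilyl)diazomethane, C[Si](C)(C)C=[N+]=[N-]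
Why: Colvin alkyne homologation: the lactol reacts through its open (Z)-hydroxy enal 8, lithio(trimethylsilyl)diazomethane adds to the aldehyde, Peterson elimination and loss of N2 give an alkylidene carbene whose 1,2-H shift delivers the terminal alkyne (C10≡C1) with the C8=C9 geometry untouched.

**Step 5**
Reactants: 9 the enyne alcohol
Product: 11 (6Z,8E)-7-[4-(benzyloxy)butyl]-2,6,8-trimethylundeca-2,6,8,10-tetraen-4-ol, via alkenylalane 10 (not isolated)
Conditions: AlMe3 (4 equiv), Cp2ZrCl2 (0.5 equiv), CH2Cl2, 0 → 23 °C; then vinyl bromide, Pd(PPh3)4 (5 mol %), ZnCl2, THF, 23 °C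
Reagents that add atoms: trimethylaluminium, C[Al](C)C; vinyl bromide, C=CBr
Why: Negishi zirconium-catalysed carboalumination adds CH3 (to C10) and Al (to C1) syn across the terminal alkyne, and palladium-catalysed cross-coupling of alane 10 with vinyl bromide proceeds with retention, so the (E)-C10=C1 bond (C9 trans to C2) and the diene are set in one flask.

**Step 6**
Reactants: 11 the tetraenol
Product: 12 (6Z,8E)-7-[4-(benzyloxy)butyl]-2,6,8-trimethylundeca-2,6,8,10-tetraen-4-one
Conditions: Dess–Martin periodinane, NaHCO3, CH2Cl2, 0 °C; used at once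
Reagents that add atoms: none
Why: Dess–Martin oxidation of the secondary allylic alcohol under buffered, non-enolising conditions gives the β,γ-unsaturated dienophile ketone without moving the C8=C9 bond.

**Step 7**
Reactants: 12 the tetraenone
Product: 13 (4aS,8aR)-4-[4-(benzyloxy)butyl]-3,4a,8,8-tetramethyl-4a,7,8,8a-tetrahydronaphthalen-1(2H)-one (cis-fused; 4a = C10, 8a = C5)
Conditions: (S)-o-tolyl-CBS oxazaborolidine (20 mol %), AlBr3 (16 mol %), CH2Cl2 (0.01 M), −78 → −20 °C
Reagents that add atoms: none
Why: Proposed new method: coordination of the chiral oxazaborolidinium Lewis acid to the C6 carbonyl lowers the enone LUMO, and the tethered diene C10=C1–C2=C3 adds across C4=C5 in a concerted, asynchronous [4+2] in which the C3–C4 bond (unsubstituted diene CH2 to the enone β-carbon) runs ahead of C5–C10, the positive charge developing at C10 being tertiary and allylic to C8=C9. The closest known reactions are Lewis-acid-promoted intramolecular Diels–Alder reactions of 1,7,9-decatrien-3-ones, AlCl3-catalysed Diels–Alder reactions of β,β-disubstituted enones and oxazaborolidinium-catalysed enantioselective Diels–Alder reactions (inter- and intramolecular) of enones and trienals; a catalytic enantioselective variant on a β,β-dimethyl enone with a fully substituted diene terminus has no precedent. Ring A is the cyclohexene of the cycloaddition, and ring B closes in the fused (type 1) mode through the four-atom tether C6–C9 when C5–C10 forms. C5 and C10 are set together: the catalyst shields one face of the bound enone so that the diene reaches the Si face of C5, and the endo position of the tether carbonyl, favoured by the Lewis acid and by the inside methyl on C10 (which would clash with an exo tether), turns this into 10S with a cis ring fusion. The step needs facial and endo/exo selectivity and the choice of the right diene; the first two rest on the catalyst together with the (E)-C10=C1 geometry and the Z-locked C8=C9 tether, the last on the fact that only the C10=C1–C2=C3 diene can reach C4=C5.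

**Step 8**
Reactants: 13 the cis-fused adduct
Product: 14 (4aS,8aR)-4-(4-hydroxybutyl)-3,4a,8,8-tetramethyl-4a,5,6,7,8,8a-hexahydronaphthalen-1(2H)-one
Conditions: H2 (1 atm), 10 % Pd/C, EtOAc–EtOH, 23 °C
Reagents that add atoms: none
Why: Heterogeneous catalytic hydrogenation saturates the cis-disubstituted C1=C2 bond and cleaves the benzyl ether by hydrogenolysis, while the tetrasubstituted C8=C9 bond is too hindered to be reduced.

**Step 9**
Reactants: 14 the cis-fused keto alcohol
Product: 17 4-[(4aS,8aS)-2,5,5,8a-tetramethyl-3,4,4a,5,6,7,8,8a-octahydronaphthalen-1-yl]butan-1-ol, via trans-fused ketone 15 (not isolated), via hydrazone 16 (not isolated)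
Conditions: KOH, diethylene glycol, 100 °C; then N2H4·H2O, 130 °C; then distil to 200 °C
Reagents that add atoms: none
Why: Under KOH the C5–H α to the ketone should equilibrate through the enolate to the more stable trans-fused ketone 15 (C10 is untouched), and Huang-Minlon Wolff–Kishner reduction of hydrazone 16 then removes the C6 oxygen that served as activating group.

**Step 10**
Reactants: 17 the bicyclic alcohol
Product: 18 4-[(4aS,8aS)-2,5,5,8a-tetramethyl-3,4,4a,5,6,7,8,8a-octahydronaphthalen-1-yl]butanal
Conditions: Dess–Martin periodinane, NaHCO3, CH2Cl2, 0 → 23 °C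
Reagents that add atoms: none
Why: Dess–Martin oxidation of a primary alcohol to the aldehyde is reliable and leaves the tetrasubstituted alkene alone.

**Step 11**
Reactants: 18 the aldehyde
Product: 19 2-methylidene-4-[(4aS,8aS)-2,5,5,8a-tetramethyl-3,4,4a,5,6,7,8,8a-octahydronaphthalen-1-yl]butanal
Conditions: 37 % aq. CH2O, pyrrolidine (10 mol %), propionic acid (10 mol %), i-PrOH, 45 °C
Reagents that add atoms: formaldehyde, C=O
Why: Organocatalytic α-methylenation (Mannich condensation of the enamine with formaldehyde, then amine elimination) converts an α-unbranched aldehyde into the 2-substituted acrolein.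

**Step 12**
Reactants: 19 the enal
Product: 20 2-methylidene-4-[(4aS,8aS)-2,5,5,8a-tetramethyl-3,4,4a,5,6,7,8,8a-octahydronaphthalen-1-yl]butan-1-ol
Conditions: NaBH4, CeCl3·7H2O, MeOH, 0 °C
Reagents that add atoms: none
Why: Luche reduction gives clean 1,2-reduction of the enal to the allylic alcohol.

**Step 13**
Reactants: 21 furan-3-carbaldehyde
Product: 22 (1R)-1-(furan-3-yl)but-3-en-1-ol
Conditions: allylSnBu3, (R)-BINOL (20 mol %), Ti(Oi-Pr)4 (10 mol %), 4 Å MS, CH2Cl2, −20 °C; aq. NaHCO3
Reagents that add atoms: allyltributylstannane, C=CC[Sn](CCCC)(CCCC)CCCC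
Why: Keck asymmetric allylation: the (R)-BINOL–titanium Lewis acid directs allyl transfer from tin to one face of the aldehyde, which should set C16 as (R) in the same sense as for benzaldehyde.

**Step 14**
Reactants: 22 the furyl alcohol
Product: 23 tert-butyl{[(1R)-1-(furan-3-yl)but-3-en-1-yl]oxy}dimethylsilane
Conditions: TBSCl, imidazole, DMF, 23 °C
Reagents that add atoms: tert-butyldimethylsilyl chloride, CC(C)(C)[Si](C)(C)Cl
Why: Standard silylation; the ether keeps the C16 oxygen from competing in the lactonisation of step 16.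

**Step 15**
Reactants: 23 the silyl ether
Product: 25 4-[(1R)-1-{[tert-butyl(dimethyl)silyl]oxy}but-3-en-1-yl]-5-hydroxyfuran-2(5H)-one (mixture at C5 of the ring), via furan endoperoxide 24 (not isolated)
Conditions: O2, hν (visible), Rose Bengal (cat.), i-Pr2NEt, CH2Cl2, −78 °C
Reagents that add atoms: oxygen, O=O
Why: [4+2] addition of singlet oxygen to the furan gives endoperoxide 24, from which the hindered amine removes the less hindered C–H remote from the substituent (Kornblum–DeLaMare fragmentation), so the carbonyl ends up distal and the hydroxyl-bearing carbon next to the side chain.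

**Step 16**
Reactants: 25 the γ-hydroxybutenolide
Product: 27 4-[(1R)-1-{[tert-butyl(dimethyl)silyl]oxy}but-3-en-1-yl]furan-2(5H)-one, via hydroxy acid 26 (not isolated)
Conditions: NaBH4, EtOH, 0 °C; then 1 M HCl to pH 2, 0 °C
Reagents that add atoms: none
Why: Borohydride reduces the open-chain aldehyde form of the γ-hydroxybutenolide, and acidification closes hydroxy acid 26 to the 4-substituted furan-2(5H)-one.

**Step 17**
Reactants: 27 the silylated butenolide
Product: 28 4-[(1R)-1-hydroxybut-3-en-1-yl]furan-2(5H)-one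
Conditions: HF·pyridine, THF, 0 → 23 °C
Reagents that add atoms: none
Why: Fluoride cleavage of the TBS ether under acidic buffering avoids base-induced opening or vinylogous enolisation of the butenolide.

**Step 18**
Reactants: 28 the butenolide carbinol; 20 the bicyclic allylic alcohol
Product: 30 di(propan-2-yl)silyl bis-ether linking the C24 oxygen of 20 and the C16 oxygen of 28, via chlorosilyl ether 29 (not isolated)
Conditions: 28, i-Pr2SiCl2 (3 equiv), imidazole, CH2Cl2, 0 °C; evaporate excess silane; then 20, imidazole, DMAP (cat.), CH2Cl2, 23 °C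
Reagents that add atoms: dichlorodi(propan-2-yl)silane, CC(C)[Si](Cl)(Cl)C(C)C
Why: Stepwise silylation with a dichlorosilane (secondary alcohol first with excess reagent, then the primary allylic alcohol) gives the unsymmetrical bis-alkoxysilane that serves as temporary tether.

**Step 19**
Reactants: 30 the tethered diene
Product: 31 4-[(4R,6Z)-7-{2-[(4aS,8aS)-2,5,5,8a-tetramethyl-3,4,4a,5,6,7,8,8a-octahydronaphthalen-1-yl]ethyl}-2,2-di(propan-2-yl)-5,8-dihydro-4H-1,3,2-dioxasilocin-4-yl]furan-2(5H)-one
Conditions: Grubbs II (10 mol %), CH2Cl2 (2 mM), 40 °C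
Reagents that add atoms: none
Why: Temporary-silicon-tethered ring-closing metathesis joins the 1,1-disubstituted and the terminal alkene in an eight-membered ring in which C24 and C15 are necessarily cis, so the trisubstituted C13=C14 bond forms with the required Z geometry.

**Step 20**
Reactants: 31 the silacycle
Product: 32 4-[(1R,3Z)-1-hydroxy-4-(hydroxymethyl)-6-[(4aS,8aS)-2,5,5,8a-tetramethyl-3,4,4a,5,6,7,8,8a-octahydronaphthalen-1-yl]hex-3-en-1-yl]furan-2(5H)-one (target)
Conditions: HF·pyridine, THF–pyridine, 0 → 23 °C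
Reagents that add atoms: none
Why: Fluoride cleaves both Si–O bonds of the tether and releases the 1,5-diol without touching the butenolide.

**Compound list**
1 | ethyl 3-methylbut-2-enoate | CCOC(=O)C=C(C)C | starting material
2 | benzyl 4-bromobutyl ether | BrCCCCOCc1ccccc1 | starting material
3 | ethyl 2-[4-(benzyloxy)butyl]-3-methylbut-3-enoate (racemic) | CCOC(=O)C(CCCCOCc1ccccc1)C(C)=C | intermediate
4 | 3-methylbut-2-enal | CC(C)=CC=O | starting material
5 | ethyl (2Z)-2-[4-(benzyloxy)butyl]-5-hydroxy-3,7-dimethylocta-2,6-dienoate (as its alkoxide, not isolated) | CCOC(=O)/C(CCCCOCc1ccccc1)=C(/C)CC(O)C=C(C)C | intermediate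
6 | 3-[4-(benzyloxy)butyl]-4-methyl-6-(2-methylprop-1-en-1-yl)-5,6-dihydro-2H-pyran-2-one (racemic) | O=C1OC(C=C(C)C)CC(C)=C1CCCCOCc2ccccc2 | intermediate
7 | 3-[4-(benzyloxy)butyl]-4-methyl-6-(2-methylprop-1-en-1-yl)-5,6-dihydro-2H-pyran-2-ol | OC1OC(C=C(C)C)CC(C)=C1CCCCOCc2ccccc2 | intermediate
8 | (2Z)-2-[4-(benzyloxy)butyl]-5-hydroxy-3,7-dimethylocta-2,6-dienal (open form of 7, not isolated) | O=C/C(CCCCOCc1ccccc1)=C(/C)CC(O)C=C(C)C | intermediate
9 | (6Z)-7-[4-(benzyloxy)butyl]-2,6-dimethylnona-2,6-dien-8-yn-4-ol | C#C/C(CCCCOCc1ccccc1)=C(/C)CC(O)C=C(C)C | intermediate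
10 | (E)-alkenyl(dimethyl)alane from 9, with AlMe2 on C1 and O–AlMe2 at C6 (not isolated) | C[Al](C)/C=C(C)/C(CCCCOCc1ccccc1)=C(/C)CC(O[Al](C)C)C=C(C)C | intermediate
11 | (6Z,8E)-7-[4-(benzyloxy)butyl]-2,6,8-trimethylundeca-2,6,8,10-tetraen-4-ol | C=C/C=C(C)/C(CCCCOCc1ccccc1)=C(/C)CC(O)C=C(C)C | intermediate
12 | (6Z,8E)-7-[4-(benzyloxy)butyl]-2,6,8-trimethylundeca-2,6,8,10-tetraen-4-one | C=C/C=C(C)/C(CCCCOCc1ccccc1)=C(/C)CC(=O)C=C(C)C | intermediate
13 | (4aS,8aR)-4-[4-(benzyloxy)butyl]-3,4a,8,8-tetramethyl-4a,7,8,8a-tetrahydronaphthalen-1(2H)-one | CC1=C(CCCCOCc3ccccc3)[C@@]2(C)C=CCC(C)(C)[C@H]2C(=O)C1 | intermediate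
14 | (4aS,8aR)-4-(4-hydroxybutyl)-3,4a,8,8-tetramethyl-4a,5,6,7,8,8a-hexahydronaphthalen-1(2H)-one | CC1=C(CCCCO)[C@@]2(C)CCCC(C)(C)[C@H]2C(=O)C1 | intermediate
15 | (4aS,8aS)-4-(4-hydroxybutyl)-3,4a,8,8-tetramethyl-4a,5,6,7,8,8a-hexahydronaphthalen-1(2H)-one (trans-fused, not isolated) | CC1=C(CCCCO)[C@@]2(C)CCCC(C)(C)[C@@H]2C(=O)C1 | intermediate
16 | hydrazone of 15 (not isolated) | CC1=C(CCCCO)[C@@]2(C)CCCC(C)(C)[C@@H]2C(=NN)C1 | intermediate
17 | 4-[(4aS,8aS)-2,5,5,8a-tetramethyl-3,4,4a,5,6,7,8,8a-octahydronaphthalen-1-yl]butan-1-ol | CC1=C(CCCCO)[C@@]2(C)CCCC(C)(C)[C@@H]2CC1 | intermediate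
18 | 4-[(4aS,8aS)-2,5,5,8a-tetramethyl-3,4,4a,5,6,7,8,8a-octahydronaphthalen-1-yl]butanal | CC1=C(CCCC=O)[C@@]2(C)CCCC(C)(C)[C@@H]2CC1 | intermediate
19 | 2-methylidene-4-[(4aS,8aS)-2,5,5,8a-tetramethyl-3,4,4a,5,6,7,8,8a-octahydronaphthalen-1-yl]butanal | CC1=C(CCC(=C)C=O)[C@@]2(C)CCCC(C)(C)[C@@H]2CC1 | intermediate
20 | 2-methylidene-4-[(4aS,8aS)-2,5,5,8a-tetramethyl-3,4,4a,5,6,7,8,8a-octahydronaphthalen-1-yl]butan-1-ol | CC1=C(CCC(=C)CO)[C@@]2(C)CCCC(C)(C)[C@@H]2CC1 | intermediate
21 | furan-3-carbaldehyde | O=Cc1ccoc1 | starting material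
22 | (1R)-1-(furan-3-yl)but-3-en-1-ol | C=CC[C@@H](O)c1ccoc1 | intermediate
23 | tert-butyl{[(1R)-1-(furan-3-yl)but-3-en-1-yl]oxy}dimethylsilane | C=CC[C@@H](O[Si](C)(C)C(C)(C)C)c1ccoc1 | intermediate
24 | 2,5-endoperoxide of furan 23 (not isolated) | C=CC[C@@H](O[Si](C)(C)C(C)(C)C)C1=CC2OOC1O2 | intermediate
25 | 4-[(1R)-1-{[tert-butyl(dimethyl)silyl]oxy}but-3-en-1-yl]-5-hydroxyfuran-2(5H)-one | C=CC[C@@H](O[Si](C)(C)C(C)(C)C)C1=CC(=O)OC1O | intermediate
26 | (2E)-3-[(1R)-1-{[tert-butyl(dimethyl)silyl]oxy}but-3-en-1-yl]-4-hydroxybut-2-enoic acid (not isolated) | C=CC[C@@H](O[Si](C)(C)C(C)(C)C)/C(CO)=C/C(=O)O | intermediate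
27 | 4-[(1R)-1-{[tert-butyl(dimethyl)silyl]oxy}but-3-en-1-yl]furan-2(5H)-one | C=CC[C@@H](O[Si](C)(C)C(C)(C)C)C1=CC(=O)OC1 | intermediate
28 | 4-[(1R)-1-hydroxybut-3-en-1-yl]furan-2(5H)-one | C=CC[C@@H](O)C1=CC(=O)OC1 | intermediate
29 | 4-[(1R)-1-{[chlorodi(propan-2-yl)silyl]oxy}but-3-en-1-yl]furan-2(5H)-one (not isolated) | C=CC[C@@H](O[Si](Cl)(C(C)C)C(C)C)C1=CC(=O)OC1 | intermediate
30 | di(propan-2-yl)silyl bis-ether of 20 (C24–O) and 28 (C16–O) | CC1=C(CCC(=C)CO[Si](C(C)C)(C(C)C)O[C@H](CC=C)C3=CC(=O)OC3)[C@@]2(C)CCCC(C)(C)[C@@H]2CC1 | intermediate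
31 | eight-membered (Z)-silacycle, 4-[(4R,6Z)-7-{2-[bicyclyl]ethyl}-2,2-di(propan-2-yl)-5,8-dihydro-4H-1,3,2-dioxasilocin-4-yl]furan-2(5H)-one | CC1=C(CC/C2=C/C[C@H](C3=CC(=O)OC3)O[Si](C(C)C)(C(C)C)OC2)[C@@]4(C)CCCC(C)(C)[C@@H]4CC1 | intermediate
32 | 4-[(1R,3Z)-1-hydroxy-4-(hydroxymethyl)-6-[(4aS,8aS)-2,5,5,8a-tetramethyl-3,4,4a,5,6,7,8,8a-octahydronaphthalen-1-yl]hex-3-en-1-yl]furan-2(5H)-one | CC1=C(CC/C(=C/C[C@@H](O)C2=CC(=O)OC2)CO)[C@@]2(C)CCCC(C)(C)[C@@H]2CC1 | target

**Totals.** 20 steps in all. Longest linear sequence: 15 steps (steps 1–12, then 18–20); the butenolide branch is steps 13–17.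

**Steps most likely to fail**

Step 7 (proposed new method). The Lewis acid may cause enolisation at C7 with migration of the C8=C9 bond into conjugation. The cycloaddition at two hindered termini may be slow. The catalyst may discriminate poorly between the enone faces or between endo and exo. The fallback gives up catalyst control and uses known chemistry. It sets out from tetraenone 12, which is cyclised with an achiral promoter (Me2AlCl, CH2Cl2, −78 → 0 °C, or thermally in toluene with BHT at 110–150 °C), as is established for 1,7,9-decatrien-3-ones. This gives the racemic cis-fused adduct, that is 13 together with its mirror image (4aR,8aS)-4-[4-(benzyloxy)butyl]-3,4a,8,8-tetramethyl-4a,7,8,8a-tetrahydronaphthalen-1(2H)-one F1. The enantiomers are separated by preparative chromatography on a chiral stationary phase, and the route is rejoined at 13.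

Step 9. Equilibration at the hindered C5 may be incomplete before reduction, which would carry cis-fused material forward. The β,γ double bond may also migrate in the hydrazone at 200 °C. The fallback separates equilibration from deoxygenation and replaces the hot anionic reduction by a hydride reduction. It sets out from 14, which is equilibrated on its own (NaOMe, MeOH, reflux; remaining 14 recycled after chromatography) to the trans-fused ketone 15. Ketone 15 is condensed with TsNHNH2 (EtOH, cat. AcOH, reflux) to N'-[(4aS,8aS)-4-(4-hydroxybutyl)-3,4a,8,8-tetramethyl-4a,5,6,7,8,8a-hexahydronaphthalen-1(2H)-ylidene]-4-methylbenzenesulfonohydrazide F2. Reduction with catecholborane (CHCl3, 0 °C) and then NaOAc·3H2O at reflux (Kabalka reduction) rejoins the route at 17.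

Step 4. The strongly basic diazo reagent may deprotonate the open hydroxy enal at a γ-position and scramble the C8=C9 geometry, or it may add only slowly to the hindered aldehyde. The fallback replaces the diazo homologation by a Wittig/elimination sequence. It sets out from lactol 7, which is treated with Ph3P=CHCl (from (chloromethyl)triphenylphosphonium chloride and KOt-Bu, THF, 0 → 23 °C) to give (6Z)-7-[4-(benzyloxy)butyl]-9-chloro-2,6-dimethylnona-2,6,8-trien-4-ol F3 (either chloroalkene isomer serves). Dehydrochlorination with excess n-BuLi (THF, −78 → 0 °C) rejoins the route at alkyne 9.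

**Further compounds**
F1 | step 7 | (4aR,8aS)-4-[4-(benzyloxy)butyl]-3,4a,8,8-tetramethyl-4a,7,8,8a-tetrahydronaphthalen-1(2H)-one | CC1=C(CCCCOCc3ccccc3)[C@]2(C)C=CCC(C)(C)[C@@H]2C(=O)C1
F2 | step 9 | N'-[(4aS,8aS)-4-(4-hydroxybutyl)-3,4a,8,8-tetramethyl-4a,5,6,7,8,8a-hexahydronaphthalen-1(2H)-ylidene]-4-methylbenzenesulfonohydrazide | CC1=C(CCCCO)[C@@]2(C)CCCC(C)(C)[C@@H]2C(=NNS(=O)(=O)c3ccc(C)cc3)C1
F3 | step 4 | (6Z)-7-[4-(benzyloxy)butyl]-9-chloro-2,6-dimethylnona-2,6,8-trien-4-ol | ClC=C/C(CCCCOCc1ccccc1)=C(/C)CC(O)C=C(C)C
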